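**Plan**
1. Cuts: the side-chain CH=CH bond (cross-metathesis); the bond from the linker CH2 to the cyclohexene sp2 carbon (alkyl–alkenyl Negishi union); C7–CH3 and C6–CH2 of the bicyclic half (methyl addition, vinylation of an enol triflate); in the oxepane, C3–C4 (ring-closing metathesis) and O1–C2 (Nicholas etherification).
2. Enabling feature: in the oxepane ring O1–C2(Me2)–C3–C4–C5–C5a–C9a, the C3–C4 bond lies farthest from the fully substituted carbons C2 and C5a. Its flanks, C5 on the angular carbon C5a and O1 on C9a, are neighbouring equatorial substituents of the cyclohexane chair, so an allyl group on C5a and a 1,1-dimethylallyl ether on the C9a oxygen already lie side by side.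
3. Both six-membered rings come from one achiral dione, 2-allyl-2-methylcyclohexane-1,3-dione. The oxepene is the only ring that is formed.
4. Forward order: desymmetrise, make the tertiary ether, close the oxepene, oxygenate C3, elaborate C6/C7, join to the cyclohexenyl triflate, add methyl, extend the allyl group, deprotect.
5. Stereochemistry: C5a/C9a from yeast reduction plus Mitsunobu inversion. C3 from epoxidation opposite the C5a methyl and hydride opening at C4. C6 from α-face hydroboration. C7 from equatorial methyl delivery. The cyclohexene quaternary carbon and carbinol from a CBS reduction of the same dione in the antipodal sense. The E alkene from cross-metathesis.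

Key step: step 9

Remark: the bicyclic half is numbered as a 1-benzoxepine (O1, C2–C5, C5a, C6–C9, C9a) and α means the face opposite the C5a methyl. (S)-Me-CBS is assumed to follow its usual large/small model with the quaternary C2 as the large group. TBS = tert-butyldimethylsilyl, TES = triethylsilyl.

**Step 1**
Reactants: 1 2-methylcyclohexane-1,3-dione; 2 allyl bromide
Product: 3 2-allyl-2-methylcyclohexane-1,3-dione
Conditions: NaOH (1 equiv), H2O, rt
Reagents that add atoms: none
Why: C-alkylation of the stabilised 1,3-diketone enolate with a soft allylic halide in water favours carbon over oxygen, and the product has no acidic C2–H left, so it cannot react twice; no stereocentre is formed.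

**Step 2**
Reactants: 3 2-allyl-2-methylcyclohexane-1,3-dione
Product: 4 (2S,3S)-2-allyl-3-hydroxy-2-methylcyclohexan-1-one (OH cis to allyl)
Conditions: baker's yeast, sucrose, H2O, 30 °C; chromatographic removal of the minor (2R,3S) diastereomer
Reagents that add atoms: none
Why: Microbial desymmetrising reduction of a prochiral 2,2-disubstituted 1,3-diketone; Prelog-type hydride delivery sets the 3S carbinol, and attack on the methyl-bearing ring face of one enantiotopic carbonyl fixes C2 as S.

**Step 3**
Reactants: 4 (2S,3S)-2-allyl-3-hydroxy-2-methylcyclohexan-1-one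
Product: 5 (1R,2S)-2-allyl-2-methyl-3-oxocyclohexyl 4-nitrobenzoate
Conditions: 4-nitrobenzoic acid, PPh3, DIAD, toluene, 0 °C → rt
Reagents that add atoms: 4-nitrobenzoic acid O=C(O)c1ccc(cc1)[N+](=O)[O-]
Why: Mitsunobu reaction in its hindered-alcohol variant with an acidic carboxylate; SN2 displacement of the alkoxyphosphonium ion inverts the carbinol to R, and the quaternary C2 rules out enone formation.

**Step 4**
Reactants: 5 (1R,2S)-2-allyl-2-methyl-3-oxocyclohexyl 4-nitrobenzoate
Product: 6 (2S,3R)-2-allyl-3-hydroxy-2-methylcyclohexan-1-one (OH trans to allyl, cis to methyl)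
Conditions: K2CO3 (cat.), MeOH, 0 °C, short contact
Reagents that add atoms: none
Why: Transesterification of the activated nitrobenzoate cleaves the acyl–oxygen bond, so the new carbinol configuration is kept; low temperature and short contact keep retro-aldol opening of the β-ketol out.

**Step 5**
Reactants: 7 2-methylbut-3-yn-2-ol
Product: 8 hexacarbonyl(μ-2-methylbut-3-yn-2-ol)dicobalt
Conditions: Co2(CO)8, CH2Cl2, rt
Reagents that add atoms: dicobalt octacarbonyl O=C=[Co](=C=O)(=C=O)(=C=O)[Co](=C=O)(=C=O)(=C=O)=C=O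
Why: Alkyne complexation with loss of two CO gives the dicobaltatetrahedrane that will stabilise a cation on the adjacent carbon.

**Step 6**
Reactants: 6 (2S,3R)-2-allyl-3-hydroxy-2-methylcyclohexan-1-one; 8 hexacarbonyl(μ-2-methylbut-3-yn-2-ol)dicobalt
Product: 10 Co2(CO)6 complex of (2S,3R)-2-allyl-2-methyl-3-[(2-methylbut-3-yn-2-yl)oxy]cyclohexan-1-one, via cobalt-stabilised propargylic cation 9 (not isolated)
Conditions: 8 (1.5 equiv), BF3·OEt2, 4 Å MS, CH2Cl2, −20 → 0 °C
Reagents that add atoms: none
Why: Nicholas etherification; the tertiary cation is stabilised by the cobalt cluster and is trapped by the ring hydroxyl acting as nucleophile, so the C–O bond of 6 and its configuration are untouched.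

**Step 7**
Reactants: 10 Co2(CO)6 complex of the propargylic ether
Product: 11 (2S,3R)-2-allyl-2-methyl-3-[(2-methylbut-3-yn-2-yl)oxy]cyclohexan-1-one
Conditions: (NH4)2Ce(NO3)6, acetone, 0 °C
Reagents that add atoms: none
Why: Oxidative decomplexation removes the cobalt cluster and frees the terminal alkyne; ketone, allyl group and tertiary ether are inert to brief exposure at 0 °C.

**Step 8**
Reactants: 11 (2S,3R)-2-allyl-2-methyl-3-[(2-methylbut-3-yn-2-yl)oxy]cyclohexan-1-one
Product: 12 (2S,3R)-2-allyl-2-methyl-3-[(2-methylbut-3-en-2-yl)oxy]cyclohexan-1-one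
Conditions: H2 (1 atm), Lindlar catalyst, quinoline, EtOAc, rt, stopped after 1 equiv H2
Reagents that add atoms: none
Why: Lindlar semihydrogenation; the terminal alkyne binds the poisoned palladium far more strongly than the allyl alkene, so it should be reduced selectively to the vinyl group.

**Step 9**
Reactants: 12 (2S,3R)-2-allyl-2-methyl-3-[(2-methylbut-3-en-2-yl)oxy]cyclohexan-1-one
Product: 13 (5aS,9aR)-2,2,5a-trimethyl-5,5a,7,8,9,9a-hexahydro-1-benzoxepin-6(2H)-one (trans-fused, C3=C4)
Conditions: Grubbs II (5–10 mol %), 1,4-benzoquinone (10 mol %), CH2Cl2 (0.002 M), 40 °C, Ar sparge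
Reagents that add atoms: none
Why: Ring-closing olefin metathesis by the Chauvin cycle: the ruthenium benzylidene first exchanges with the open allyl CH=CH2 on C5a, the new alkylidene adds intramolecularly across the vinyl group next to C2 to give a ruthenacyclobutane, and cycloreversion releases the C3=C4 alkene while Ru=CH2 carries the chain and ethylene leaves the solution. The closest known reaction type is RCM of allyl/1,1-dimethylallyl ether dienes to 2,2-dimethyl-substituted dihydropyrans and oxepenes fused to six-membered rings. One ring is closed, the seven-membered oxepene, by joining the two internal alkene carbons of a 1,8-diene (C3 to C4), and the ring size allows only the Z alkene. No stereocentre is created and C5a and C9a are not touched, so the trans ring fusion is carried over from 12. The selectivity needed is cyclisation over acyclic diene metathesis and over allyl-to-propenyl isomerisation: in the chair with the C5a methyl axial, the allyl arm and the ether oxygen are both equatorial and gauche, the gem-dimethyl group at C2 folds the ether arm back (Thorpe–Ingold effect), the hindered vinyl group cannot homodimerise, and high dilution, ethylene removal and benzoquinone cover the rest.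

**Step 10**
Reactants: 13 (5aS,9aR)-2,2,5a-trimethyl-5,5a,7,8,9,9a-hexahydro-1-benzoxepin-6(2H)-one
Product: 14 (3R,4R,5aS,9aR)-3,4-epoxy-2,2,5a-trimethyloctahydro-1-benzoxepin-6(2H)-one (oxirane on the α face)
Conditions: mCPBA, NaHCO3, CH2Cl2, 0 °C → rt
Reagents that add atoms: 3-chloroperoxybenzoic acid OOC(=O)c1cccc(Cl)c1
Why: Prilezhaev epoxidation; the peracid is expected to come from the α face because the axial C5a methyl overhangs the β face of C4, which sets C3 and C4 (both R), and buffering at low temperature keeps Baeyer–Villiger oxidation of the hindered ketone out.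

**Step 11**
Reactants: 14 (3R,4R,5aS,9aR)-3,4-epoxy-2,2,5a-trimethyloctahydro-1-benzoxepin-6(2H)-one
Product: 16 (3R,4R,5aS,9aR)-3,4-epoxy-2,2,5a-trimethyl-2,3,4,5,5a,8,9,9a-octahydro-1-benzoxepin-6-yl trifluoromethanesulfonate, via potassium enolate 15 (not isolated)
Conditions: KHMDS, THF, −78 °C; then PhNTf2, −78 → 0 °C
Reagents that add atoms: potassium hexamethyldisilazide [K+].C[Si](C)(C)[N-][Si](C)(C)C (potassium of 15); N-phenylbis(trifluoromethanesulfonimide) O=S(=O)(N(c1ccccc1)S(=O)(=O)C(F)(F)F)C(F)(F)F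
Why: Enol triflate formation by O-sulfonylation of a kinetic enolate; deprotonation is possible only at C7 because C5a is quaternary, and the oxirane is inert to the amide base at −78 °C.

**Step 12**
Reactants: 16 enol triflate
Product: 17 (3R,4R,5aR,9aR)-3,4-epoxy-2,2,5a-trimethyl-6-vinyl-2,3,4,5,5a,8,9,9a-octahydro-1-benzoxepine
Conditions: CH2=CHSnBu3, Pd(PPh3)4 (5 mol %), LiCl, THF, 65 °C
Reagents that add atoms: tributyl(vinyl)stannane C=C[Sn](CCCC)(CCCC)CCCC
Why: Stille coupling of an enol triflate with LiCl as promoter is neutral, tolerates the epoxide, and brings in both linker carbons with a small partner at the neopentyl-type sp2 carbon.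

**Step 13**
Reactants: 17 vinyl epoxide-bearing diene
Product: 18 (3R,5aR,9aR)-2,2,5a-trimethyl-6-vinyl-2,3,4,5,5a,8,9,9a-octahydro-1-benzoxepin-3-ol
Conditions: LiEt3BH, THF, 0 → 65 °C; then H2O
Reagents that add atoms: none
Why: SN2 reduction of an epoxide with Super-Hydride; hydride attacks C4, the oxirane carbon remote from the fully substituted C2 and its electron-withdrawing oxygen, so the C3–O bond keeps its α orientation (3R). No ketone is left in the molecule at this stage.

**Step 14**
Reactants: 18 oxepanol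
Product: 19 3-O-TBS ether of 18, (3R,5aR,9aR)-3-(tert-butyldimethylsilyloxy)-2,2,5a-trimethyl-6-vinyl-2,3,4,5,5a,8,9,9a-octahydro-1-benzoxepine
Conditions: TBSOTf, 2,6-lutidine, CH2Cl2, 0 °C
Reagents that add atoms: tert-butyldimethylsilyl trifluoromethanesulfonate CC(C)(C)[Si](C)(C)OS(=O)(=O)C(F)(F)F
Why: Silylation with the reactive silyl triflate covers the hindered secondary carbinol so that only C7 is oxidised later.

**Step 15**
Reactants: 19 3-O-TBS diene
Product: 22 (3R,5aR,6R,7R,9aR)-3-(tert-butyldimethylsilyloxy)-6-(2-hydroxyethyl)-2,2,5a-trimethyldecahydro-1-benzoxepin-7-ol, via B-alkyl-9-BBN adduct 20 (not isolated), via C7 borane 21 (not isolated)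
Conditions: 9-BBN (1.1 equiv), THF, 0 °C → rt; BH3·THF, 0 °C → rt; NaOH, H2O2, 0 °C → rt
Reagents that add atoms: 9-borabicyclo[3.3.1]nonane B1C2CCCC1CCC2 (boron of 20 and 21); borane–THF B.C1CCOC1 (boron at C7 of 21); hydrogen peroxide OO
Why: Sequential hydroboration–oxidation; 9-BBN takes only the terminal vinyl carbon. BH3 then adds syn across C6=C7 from the α face, away from the axial C5a methyl, with boron on the less substituted C7. This sets C6–H α (6R) and, after retentive oxidation, the equatorial 7α-hydroxyl.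

**Step 16**
Reactants: 22 diol
Product: 23 (3R,5aR,6R,7R,9aR)-3-(tert-butyldimethylsilyloxy)-6-(2-iodoethyl)-2,2,5a-trimethyldecahydro-1-benzoxepin-7-ol
Conditions: I2, PPh3, imidazole, CH2Cl2, 0 °C
Reagents that add atoms: iodine II
Why: Appel-type iodination picks the primary alcohol over the ring carbinol on steric grounds, and the low temperature should keep the C7 hydroxyl from closing a tetrahydrofuran.

**Step 17**
Reactants: 23 iodo alcohol
Product: 24 (3R,5aR,6R,9aR)-3-(tert-butyldimethylsilyloxy)-6-(2-iodoethyl)-2,2,5a-trimethyloctahydro-1-benzoxepin-7(2H)-one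
Conditions: Dess–Martin periodinane, NaHCO3, CH2Cl2, 0 °C → rt
Reagents that add atoms: none
Why: Dess–Martin oxidation is neutral and spares the alkyl iodide and silyl ether; C6 keeps its configuration because the equatorial side chain is also the more stable epimer.

**Step 18**
Reactants: 3 2-allyl-2-methylcyclohexane-1,3-dione
Product: 25 (2R,3R)-2-allyl-3-hydroxy-2-methylcyclohexan-1-one (OH cis to allyl)
Conditions: (S)-Me-CBS (20 mol %), catecholborane, toluene, −78 → −40 °C
Reagents that add atoms: none
Why: CBS reduction used as a desymmetrisation of the prochiral diketone; the oxazaborolidine sets the 3R carbinol (quaternary C2 large, C4H2 small), and hydride entry on the methyl-bearing ring face puts OH cis to allyl, which fixes C2 as R.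

**Step 19**
Reactants: 25 (2R,3R)-ketol
Product: 26 (2R,3R)-2-allyl-3-(tert-butyldimethylsilyloxy)-2-methylcyclohexan-1-one
Conditions: TBSOTf (1.1 equiv), 2,6-lutidine, CH2Cl2, −78 → 0 °C
Reagents that add atoms: tert-butyldimethylsilyl trifluoromethanesulfonate CC(C)(C)[Si](C)(C)OS(=O)(=O)C(F)(F)F
Why: Silylation of the neopentyl-type carbinol blocks retro-aldol chemistry in the enolate steps that follow; limiting the reagent avoids silyl enol ether formation.

**Step 20**
Reactants: 26 silyloxy ketone
Product: 28 (2R,3R)-2-allyl-3-(tert-butyldimethylsilyloxy)-2,6-dimethylcyclohexan-1-one (C6 epimers), via lithium enolate 27 (not isolated)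
Conditions: LDA, THF, −78 °C; MeI, −78 → −20 °C
Reagents that add atoms: lithium diisopropylamide [Li+].CC(C)[N-]C(C)C (lithium of 27); iodomethane CI
Why: Enolate alkylation; only C6 carries α-hydrogens, so the regiochemistry is unambiguous, and the C6 configuration is erased in the next step.

**Step 21**
Reactants: 28 dimethyl ketone
Product: 30 (5R,6R)-6-allyl-5-(tert-butyldimethylsilyloxy)-2,6-dimethylcyclohex-1-en-1-yl trifluoromethanesulfonate, via tetrasubstituted potassium enolate 29 (not isolated)
Conditions: KHMDS, THF, −78 → 0 °C; PhNTf2, −78 °C → rt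
Reagents that add atoms: potassium hexamethyldisilazide [K+].C[Si](C)(C)[N-][Si](C)(C)C (potassium of 29); N-phenylbis(trifluoromethanesulfonimide) O=S(=O)(N(c1ccccc1)S(=O)(=O)C(F)(F)F)C(F)(F)F
Why: Enol triflate formation as practised on 2,2,6-trisubstituted cyclohexanones; the single remaining α-hydrogen gives one enolate and therefore the tetrasubstituted alkene of the target.

**Step 22**
Reactants: 24 iodo ketone; 30 cyclohexenyl triflate
Product: 32 (3R,5aR,6R,9aR)-6-{2-[(5R,6S)-6-allyl-5-(tert-butyldimethylsilyloxy)-2,6-dimethylcyclohex-1-en-1-yl]ethyl}-3-(tert-butyldimethylsilyloxy)-2,2,5a-trimethyloctahydro-1-benzoxepin-7(2H)-one, via alkylzinc iodide 31 (not isolated)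
Conditions: 24, Zn dust (activated), LiCl, THF, 40 °C; then 30, Pd2(dba)3 (5 mol %), SPhos (12 mol %), THF/NMP, 60 °C
Reagents that add atoms: zinc [Zn] (in 31)
Why: Negishi alkyl–alkenyl coupling; zinc inserts into the primary C–I bond without touching the ketone, and an electron-rich bulky biarylphosphine on palladium should make reductive elimination faster than β-hydride elimination; no stereocentre is involved.

**Step 23**
Reactants: 32 coupled ketone
Product: 33 (3R,5aR,6R,7S,9aR)-6-{2-[(5R,6S)-6-allyl-5-(tert-butyldimethylsilyloxy)-2,6-dimethylcyclohex-1-en-1-yl]ethyl}-3-(tert-butyldimethylsilyloxy)-2,2,5a,7-tetramethyldecahydro-1-benzoxepin-7-ol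
Conditions: CeCl3 (dried), MeLi, THF, −78 °C; then 32, −78 °C
Reagents that add atoms: methyllithium [Li]C
Why: Organocerium 1,2-addition suppresses enolisation of the α-branched ketone; methyl enters along the equatorial α path because the axial β path is blocked by the 1,3-related axial C5a methyl, giving the axial 7β-hydroxyl (7S).

**Step 24**
Reactants: 33 tertiary alcohol; 34 2-methylbut-3-en-2-ol
Product: 35 3,5'-bis-O-TBS derivative of the target, i.e. 33 with the allyl group extended to (E)-4-hydroxy-4-methylpent-2-en-1-yl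
Conditions: 34 (10 equiv), Hoveyda–Grubbs II (10 mol %), CH2Cl2, 40 °C
Reagents that add atoms: none
Why: Olefin cross-metathesis between a readily reacting terminal allyl group and a slowly dimerising tertiary allylic alcohol is selective for the cross product and for the E alkene; the tetrasubstituted ring alkene is inert.

**Step 25**
Reactants: 35 bis-silyl ether
Product: 36 target
Conditions: TBAF, THF, rt → 50 °C
Reagents that add atoms: none
Why: Fluoride desilylation frees both hindered secondary carbinols under basic conditions that do not ionise the tertiary allylic alcohol; no stereocentre is affected.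

**Compound list**
1 | 2-methylcyclohexane-1,3-dione | CC1C(=O)CCCC1=O | starting material
2 | allyl bromide | C=CCBr | starting material
3 | 2-allyl-2-methylcyclohexane-1,3-dione | C=CCC1(C)C(=O)CCCC1=O | intermediate
4 | (2S,3S)-2-allyl-3-hydroxy-2-methylcyclohexan-1-one | C=CC[C@]1(C)C(=O)CCC[C@@H]1O | intermediate
5 | (1R,2S)-2-allyl-2-methyl-3-oxocyclohexyl 4-nitrobenzoate | C=CC[C@]1(C)C(=O)CCC[C@H]1OC(=O)c1ccc(cc1)[N+](=O)[O-] | intermediate
6 | (2S,3R)-2-allyl-3-hydroxy-2-methylcyclohexan-1-one | C=CC[C@]1(C)C(=O)CCC[C@H]1O | intermediate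
7 | 2-methylbut-3-yn-2-ol | C#CC(C)(C)O | starting material
8 | hexacarbonyl(μ-2-methylbut-3-yn-2-ol)dicobalt | CC(C)(O)C12[Co]3(=C=O)(=C=O)(=C=O)[Co]1(=C=O)(=C=O)(=C=O)C23 | intermediate
9 | cobalt-stabilised propargylic cation | C[C+](C)C12[Co]3(=C=O)(=C=O)(=C=O)[Co]1(=C=O)(=C=O)(=C=O)C23 | intermediate
10 | Co2(CO)6 complex of (2S,3R)-2-allyl-2-methyl-3-[(2-methylbut-3-yn-2-yl)oxy]cyclohexan-1-one | C=CC[C@]1(C)C(=O)CCC[C@H]1OC(C)(C)C23[Co]4(=C=O)(=C=O)(=C=O)[Co]2(=C=O)(=C=O)(=C=O)C34 | intermediate
11 | (2S,3R)-2-allyl-2-methyl-3-[(2-methylbut-3-yn-2-yl)oxy]cyclohexan-1-one | C=CC[C@]1(C)C(=O)CCC[C@H]1OC(C)(C)C#C | intermediate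
12 | (2S,3R)-2-allyl-2-methyl-3-[(2-methylbut-3-en-2-yl)oxy]cyclohexan-1-one | C=CC[C@]1(C)C(=O)CCC[C@H]1OC(C)(C)C=C | intermediate
13 | (5aS,9aR)-2,2,5a-trimethyl-5,5a,7,8,9,9a-hexahydro-1-benzoxepin-6(2H)-one | O=C1CCC[C@H]2OC(C)(C)C=CC[C@]12C | intermediate
14 | (3R,4R,5aS,9aR)-3,4-epoxy-2,2,5a-trimethyloctahydro-1-benzoxepin-6(2H)-one | O=C1CCC[C@H]2OC(C)(C)[C@@H]3O[C@@H]3C[C@]12C | intermediate
15 | potassium enolate of 14 | [K+].[O-]C1=CCC[C@H]2OC(C)(C)[C@@H]3O[C@@H]3C[C@]12C | intermediate
16 | (3R,4R,5aS,9aR)-3,4-epoxy-2,2,5a-trimethyl-2,3,4,5,5a,8,9,9a-octahydro-1-benzoxepin-6-yl trifluoromethanesulfonate | O=S(=O)(OC1=CCC[C@H]2OC(C)(C)[C@@H]3O[C@@H]3C[C@]12C)C(F)(F)F | intermediate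
17 | (3R,4R,5aR,9aR)-3,4-epoxy-2,2,5a-trimethyl-6-vinyl-2,3,4,5,5a,8,9,9a-octahydro-1-benzoxepine | C=CC1=CCC[C@H]2OC(C)(C)[C@@H]3O[C@@H]3C[C@]12C | intermediate
18 | (3R,5aR,9aR)-2,2,5a-trimethyl-6-vinyl-2,3,4,5,5a,8,9,9a-octahydro-1-benzoxepin-3-ol | C=CC1=CCC[C@H]2OC(C)(C)[C@H](O)CC[C@]12C | intermediate
19 | 3-O-TBS ether of 18 | C=CC1=CCC[C@H]2OC(C)(C)[C@H](O[Si](C)(C)C(C)(C)C)CC[C@]12C | intermediate
20 | B-alkyl-9-BBN adduct of 19 | B1(CCC3=CCC[C@H]4OC(C)(C)[C@H](O[Si](C)(C)C(C)(C)C)CC[C@]34C)C2CCCC1CCC2 | intermediate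
21 | C7 borane of 20 | B1(CC[C@@H]3[C@@]4(C)CC[C@@H](O[Si](C)(C)C(C)(C)C)C(C)(C)O[C@@H]4CC[C@H]3B)C2CCCC1CCC2 | intermediate
22 | (3R,5aR,6R,7R,9aR)-3-(tert-butyldimethylsilyloxy)-6-(2-hydroxyethyl)-2,2,5a-trimethyldecahydro-1-benzoxepin-7-ol | OCC[C@@H]1[C@@]2(C)CC[C@@H](O[Si](C)(C)C(C)(C)C)C(C)(C)O[C@@H]2CC[C@H]1O | intermediate
23 | (3R,5aR,6R,7R,9aR)-3-(tert-butyldimethylsilyloxy)-6-(2-iodoethyl)-2,2,5a-trimethyldecahydro-1-benzoxepin-7-ol | ICC[C@@H]1[C@@]2(C)CC[C@@H](O[Si](C)(C)C(C)(C)C)C(C)(C)O[C@@H]2CC[C@H]1O | intermediate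
24 | (3R,5aR,6R,9aR)-3-(tert-butyldimethylsilyloxy)-6-(2-iodoethyl)-2,2,5a-trimethyloctahydro-1-benzoxepin-7(2H)-one | ICC[C@@H]1[C@@]2(C)CC[C@@H](O[Si](C)(C)C(C)(C)C)C(C)(C)O[C@@H]2CCC1=O | intermediate
25 | (2R,3R)-2-allyl-3-hydroxy-2-methylcyclohexan-1-one | C=CC[C@@]1(C)C(=O)CCC[C@H]1O | intermediate
26 | (2R,3R)-2-allyl-3-(tert-butyldimethylsilyloxy)-2-methylcyclohexan-1-one | C=CC[C@@]1(C)C(=O)CCC[C@H]1O[Si](C)(C)C(C)(C)C | intermediate
27 | lithium enolate of 26 | [Li+].C=CC[C@@]1(C)C([O-])=CCC[C@H]1O[Si](C)(C)C(C)(C)C | intermediate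
28 | (2R,3R)-2-allyl-3-(tert-butyldimethylsilyloxy)-2,6-dimethylcyclohexan-1-one (C6 epimers) | C=CC[C@@]1(C)C(=O)C(C)CC[C@H]1O[Si](C)(C)C(C)(C)C | intermediate
29 | tetrasubstituted potassium enolate of 28 | [K+].C=CC[C@@]1(C)C([O-])=C(C)CC[C@H]1O[Si](C)(C)C(C)(C)C | intermediate
30 | (5R,6R)-6-allyl-5-(tert-butyldimethylsilyloxy)-2,6-dimethylcyclohex-1-en-1-yl trifluoromethanesulfonate | C=CC[C@@]1(C)C(OS(=O)(=O)C(F)(F)F)=C(C)CC[C@H]1O[Si](C)(C)C(C)(C)C | intermediate
31 | alkylzinc iodide from 24 | I[Zn]CC[C@@H]1[C@@]2(C)CC[C@@H](O[Si](C)(C)C(C)(C)C)C(C)(C)O[C@@H]2CCC1=O | intermediate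
32 | coupled bis-TBS C7 ketone (name as in step 22) | CC1=C(CC[C@@H]2[C@@]3(C)CC[C@@H](O[Si](C)(C)C(C)(C)C)C(C)(C)O[C@@H]3CCC2=O)[C@](C)(CC=C)[C@H](O[Si](C)(C)C(C)(C)C)CC1 | intermediate
33 | bis-TBS allyl tertiary alcohol (name as in step 23) | CC1=C(CC[C@@H]2[C@@]3(C)CC[C@@H](O[Si](C)(C)C(C)(C)C)C(C)(C)O[C@@H]3CC[C@]2(C)O)[C@](C)(CC=C)[C@H](O[Si](C)(C)C(C)(C)C)CC1 | intermediate
34 | 2-methylbut-3-en-2-ol | C=CC(C)(C)O | starting material
35 | 3,5'-bis-O-TBS derivative of the target | CC1=C(CC[C@@H]2[C@@]3(C)CC[C@@H](O[Si](C)(C)C(C)(C)C)C(C)(C)O[C@@H]3CC[C@]2(C)O)[C@](C)(C/C=C/C(C)(C)O)[C@H](O[Si](C)(C)C(C)(C)C)CC1 | intermediate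
36 | target | CC1=C(CC[C@@H]2[C@@]3(C)CC[C@@H](O)C(C)(C)O[C@@H]3CC[C@]2(C)O)[C@](C)(C/C=C/C(C)(C)O)[C@H](O)CC1 | target

**Step count**
Total steps: 25.
Longest linear sequence: 20 (steps 1–4, 6–17, 22–25). Step 5 and steps 18–21 are side branches.

**Steps most likely to fail**

Step 6 (Nicholas etherification). Proton loss from the tertiary cobalt-stabilised cation to the enyne complex may outrun capture by the crowded neopentyl-type carbinol, and the product may re-ionise under the Lewis acid. The fallback sets out from 6 and changes the way the O1–C2 bond is made. Gold(I)-catalysed intermolecular hydroalkoxylation of 3-methylbuta-1,2-diene [(IPr)AuCl/AgOTf, DMF, rt] adds the O–H bond at the dimethyl-substituted allene terminus. It comes back to the route directly at 12, bypassing 8–11. No compound outside the list is made (F0).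

Step 10 (epoxidation). The peracid may be delivered to the β face, or show poor facial discrimination, because the pseudo-axial methyl of the C2 gem-dimethyl group screens the α face while the C5a methyl screens the β face. The fallback sets out from 13 and inverts the facial outcome by way of a halohydrin. NBS in aqueous DME forms the bromonium ion on the more open face, and water opens it anti at C4. This gives (3S,4R,5aS,9aR)-3-bromo-4-hydroxy-2,2,5a-trimethyloctahydro-1-benzoxepin-6(2H)-one F1. K2CO3 in MeOH then closes the alkoxide onto C3 from the α side, which returns to the route at 14.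

Step 22 (Negishi union). Transmetalation and reductive elimination at an alkenylpalladium flanked by a quaternary carbon and a methyl-bearing alkene carbon may be slow. Protodezincation, β-hydride elimination or carbopalladation of the neighbouring allyl group could then take over. The fallback sets out from 23 and uses a more nucleophilic boron ate complex with C7 kept at the alcohol oxidation level.
- TESOTf/2,6-lutidine gives the 7-O-triethylsilyl iodide F2.
- Lithium–iodine exchange (t-BuLi, Et2O, −78 °C) and trapping with B-methoxy-9-BBN gives the lithium B-alkyl-B-methoxy-9-BBN borinate F3.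
- This is coupled in the same flask with 30 under B-alkyl Suzuki–Miyaura conditions [PdCl2(dppf), AsPh3, Cs2CO3, DMF/H2O] to give the coupled 7-O-TES bis-TBS ether F4.
- PPTS in MeOH removes only the triethylsilyl group to give the coupled C7 alcohol F5.
- Dess–Martin oxidation comes back to the route at 32.

**Further compounds**
F0 | step 6 | none | none
F1 | step 10 | (3S,4R,5aS,9aR)-3-bromo-4-hydroxy-2,2,5a-trimethyloctahydro-1-benzoxepin-6(2H)-one | O=C1CCC[C@H]2OC(C)(C)[C@@H](Br)[C@H](O)C[C@]12C
F2 | step 22 | 7-O-triethylsilyl iodide (TES ether of 23) | ICC[C@@H]1[C@@]2(C)CC[C@@H](O[Si](C)(C)C(C)(C)C)C(C)(C)O[C@@H]2CC[C@H]1O[Si](CC)(CC)CC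
F3 | step 22 | lithium B-alkyl-B-methoxy-9-BBN borinate | [Li+].CO[B-]1(CC[C@@H]3[C@@]4(C)CC[C@@H](O[Si](C)(C)C(C)(C)C)C(C)(C)O[C@@H]4CC[C@H]3O[Si](CC)(CC)CC)C2CCCC1CCC2
F4 | step 22 | coupled 7-O-TES bis-TBS ether | CC1=C(CC[C@@H]2[C@@]3(C)CC[C@@H](O[Si](C)(C)C(C)(C)C)C(C)(C)O[C@@H]3CC[C@H]2O[Si](CC)(CC)CC)[C@](C)(CC=C)[C@H](O[Si](C)(C)C(C)(C)C)CC1
F5 | step 22 | coupled C7 alcohol | CC1=C(CC[C@@H]2[C@@]3(C)CC[C@@H](O[Si](C)(C)C(C)(C)C)C(C)(C)O[C@@H]3CC[C@H]2O)[C@](C)(CC=C)[C@H](O[Si](C)(C)C(C)(C)C)CC1
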